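## Retrosynthetic overview

1. Target 9 ⇒ 5‑O‑(3,7‑dimethylocta‑1,6‑dien‑3‑yl) ether 7 by a retro aromatic Claisen ([3,3]) step. The rearrangement makes the C6–C1'' bond and the C2''=C3'' alkene, and C6 is the only open ortho position of O5.
2. 7 ⇒ propargyl ether 6 (semi‑hydrogenation) ⇒ phenol 3 + dehydrolinalool 4 (copper‑catalysed O‑propargylation at the tertiary carbon).
3. 3 ⇒ (2S)‑hesperetin 1 by methylation of the two non‑chelated phenols.
4. Ring order: no ring is built. Rings A, B and C and the C2 stereocenter come with natural 1, and C2 is never touched.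

Assumption: 1 is bought optically pure (citrus‑derived, ee checked by chiral HPLC) and 4 is racemic, so the ether carbon in 5–7 is an uncontrolled, transient center that step 4 erases; it is left undefined in the SMILES.

## Route

**Step 1**
Reactants: 1 (2S)‑hesperetin [(2S)‑5,7‑dihydroxy‑2‑(3‑hydroxy‑4‑methoxyphenyl)chroman‑4‑one]
Product: 3 (2S)‑5‑hydroxy‑7‑methoxy‑2‑(3,4‑dimethoxyphenyl)chroman‑4‑one, via 7‑O‑methylhesperetin 2 (not isolated)
Conditions: TMSCHN2 (3 equiv), iPr2NEt, MeOH/MeCN, 0 °C to rt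
Reagents that add atoms: trimethylsilyldiazomethane, C[Si](C)(C)C=[N+]=[N-]
Why: O‑methylation of phenols by diazomethane released in situ from TMSCHN2 and MeOH takes the acidic 7‑OH first and the 3'‑OH second, leaves the 5‑OH that is hydrogen‑bonded to the C4 carbonyl, and is too mild to open the pyranone ring, so the bought (2S) center is kept.

**Step 2**
Reactants: 3 (2S)‑5‑hydroxy‑7‑methoxy‑2‑(3,4‑dimethoxyphenyl)chroman‑4‑one; 4 (±)‑dehydrolinalool (3,7‑dimethyloct‑6‑en‑1‑yn‑3‑ol)
Product: 6 (2S)‑5‑[(3,7‑dimethyloct‑6‑en‑1‑yn‑3‑yl)oxy]‑7‑methoxy‑2‑(3,4‑dimethoxyphenyl)chroman‑4‑one (1:1 epimers at the ether carbon), via dehydrolinalyl trifluoroacetate 5 (not isolated)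
Conditions: 4, (CF3CO)2O, DBU, MeCN, −5 °C; then 3, DBU, CuCl2·2H2O (1 mol %), MeCN, −5 to 0 °C
Reagents that add atoms: none
Why: Copper‑catalysed propargylic etherification (Godfrey type), in which the copper acetylide of 5 loses trifluoroacetate to a copper allenylidene/propargyl cation that the DBU‑generated 5‑phenoxide attacks at the tertiary carbon; the new ether carbon is not controlled and C2 is not involved.

**Step 3**
Reactants: 6 (2S)‑5‑[(3,7‑dimethyloct‑6‑en‑1‑yn‑3‑yl)oxy]‑7‑methoxy‑2‑(3,4‑dimethoxyphenyl)chroman‑4‑one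
Product: 7 (2S)‑5‑[(3,7‑dimethylocta‑1,6‑dien‑3‑yl)oxy]‑7‑methoxy‑2‑(3,4‑dimethoxyphenyl)chroman‑4‑one (1:1 epimers at the ether carbon)
Conditions: H2 (1 atm), Pd/CaCO3 poisoned with Pb(OAc)2, quinoline, EtOAc, rt, stopped at 1 equiv H2
Reagents that add atoms: none
Why: Lindlar semi‑hydrogenation of the terminal alkyne on the lead‑poisoned palladium surface stops at the vinyl group, and the trisubstituted alkene, the aryl ketone and the tertiary allylic ether are inert under these conditions.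

**Step 4**
Reactants: 7 (2S)‑5‑[(3,7‑dimethylocta‑1,6‑dien‑3‑yl)oxy]‑7‑methoxy‑2‑(3,4‑dimethoxyphenyl)chroman‑4‑one
Product: 9 (2S)‑6‑[(2E)‑3,7‑dimethylocta‑2,6‑dien‑1‑yl]‑5‑hydroxy‑7‑methoxy‑2‑(3,4‑dimethoxyphenyl)chroman‑4‑one (target), via ortho‑dienone tautomer 8 (not isolated)
Conditions: degassed PhMe, 110 °C, 2–4 h; then AgNO3‑impregnated silica to remove the Z isomer
Reagents that add atoms: none
Why: Aromatic Claisen rearrangement, a [3,3]‑sigmatropic shift through a chair transition state, bonds the vinyl terminus to C6 (the only free ortho position) and turns the tertiary ether carbon into the C2''=C3'' alkene with the homoprenyl chain preferentially pseudo‑equatorial (E major), after which dienone 8 tautomerises to the chelated phenol; the ether stereocenter disappears and C2 is untouched under neutral heating.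

## Compound list

1 | (2S)‑hesperetin, (2S)‑5,7‑dihydroxy‑2‑(3‑hydroxy‑4‑methoxyphenyl)chroman‑4‑one | COc1ccc([C@@H]2CC(=O)c3c(cc(O)cc3O)O2)cc1O | starting material
2 | 7‑O‑methylhesperetin, (2S)‑5‑hydroxy‑2‑(3‑hydroxy‑4‑methoxyphenyl)‑7‑methoxychroman‑4‑one, not isolated | COc1ccc([C@@H]2CC(=O)c3c(cc(OC)cc3O)O2)cc1O | intermediate
3 | (2S)‑5‑hydroxy‑7‑methoxy‑2‑(3,4‑dimethoxyphenyl)chroman‑4‑one | COc1ccc([C@@H]2CC(=O)c3c(cc(OC)cc3O)O2)cc1OC | intermediate
4 | (±)‑dehydrolinalool, 3,7‑dimethyloct‑6‑en‑1‑yn‑3‑ol | C#CC(C)(O)CCC=C(C)C | starting material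
5 | 3,7‑dimethyloct‑6‑en‑1‑yn‑3‑yl trifluoroacetate, not isolated | C#CC(C)(CCC=C(C)C)OC(=O)C(F)(F)F | intermediate
6 | (2S)‑5‑[(3,7‑dimethyloct‑6‑en‑1‑yn‑3‑yl)oxy]‑7‑methoxy‑2‑(3,4‑dimethoxyphenyl)chroman‑4‑one, 1:1 epimers at the ether carbon | COc1ccc([C@@H]2CC(=O)c3c(cc(OC)cc3OC(C)(C#C)CCC=C(C)C)O2)cc1OC | intermediate
7 | (2S)‑5‑[(3,7‑dimethylocta‑1,6‑dien‑3‑yl)oxy]‑7‑methoxy‑2‑(3,4‑dimethoxyphenyl)chroman‑4‑one, 1:1 epimers at the ether carbon | COc1ccc([C@@H]2CC(=O)c3c(cc(OC)cc3OC(C)(C=C)CCC=C(C)C)O2)cc1OC | intermediate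
8 | (2S)‑6‑[(2E)‑3,7‑dimethylocta‑2,6‑dien‑1‑yl]‑7‑methoxy‑2‑(3,4‑dimethoxyphenyl)‑2,3‑dihydro‑4H‑chromene‑4,5(6H)‑dione, ortho‑dienone, C6 undefined, not isolated | COc1ccc([C@@H]2CC(=O)C3=C(C=C(OC)C(C/C=C(\C)CCC=C(C)C)C3=O)O2)cc1OC | intermediate
9 | (2S)‑6‑[(2E)‑3,7‑dimethylocta‑2,6‑dien‑1‑yl]‑5‑hydroxy‑7‑methoxy‑2‑(3,4‑dimethoxyphenyl)chroman‑4‑one, CNP0310479.1 | COc1ccc([C@@H]2CC(=O)c3c(cc(OC)c(C/C=C(\C)CCC=C(C)C)c3O)O2)cc1OC | target

## Step count and risks

Total step count: 4. Longest linear sequence: 4 steps (1 → 3 → 6 → 7 → 9).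

The three steps most likely to fail are steps 2, 3 and 4; step 4 is the most serious for the purity of the target.

**Step 2.** The 5‑OH is hydrogen‑bonded to the C4 carbonyl and hindered, so capture of a tertiary propargyl electrophile may be slow. DBU could also open the pyranone ring to the 2'‑hydroxychalcone (E1cB) and erode the ee at C2, so the ee of 6 is checked by chiral HPLC. The fallback sets out from 3 and uses a primary electrophile under neutral conditions. Mitsunobu etherification with geraniol (PPh3, DIAD, THF, 0 °C to rt) gives (2S)‑5‑{[(2E)‑3,7‑dimethylocta‑2,6‑dien‑1‑yl]oxy}‑7‑methoxy‑2‑(3,4‑dimethoxyphenyl)chroman‑4‑one F1. A Lewis‑acid‑promoted 1,3‑shift of the geranyl group from O5 to the neighbouring C6 (Bi(OTf)3 cat., CH2Cl2, 0 °C) then gives the target with the E alkene carried over from geraniol. This fallback comes back to the route at 9.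

**Step 3.** Over‑reduction of the vinyl group to ethyl, or hydrogenolysis of the propargylic C–O bond, would give by‑products that are hard to separate from 7. The fallback sets out from 3 and avoids the alkyne altogether. (±)‑Linalool is converted (n‑BuLi, Boc2O, THF) into tert‑butyl 3,7‑dimethylocta‑1,6‑dien‑3‑yl carbonate F2. Allylic etherification of 3 with it under zerovalent palladium catalysis (Pd(PPh3)4, THF, 0 °C, short reaction time to keep the kinetic branched ether) gives the tertiary allyl ether directly. This fallback comes back to the route at 7.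

**Step 4.** The rearrangement fixes the position (C6) but controls the alkene geometry only through the modest preference of the chair transition state for an equatorial homoprenyl chain over an equatorial methyl. By analogy with other linalyl‑type ethers, an E:Z ratio of only about 2–3:1 should be expected. The Z (neryl) isomer, recognisable by its C3'' methyl 13C shift, must be removed on AgNO3‑silica or by preparative HPLC. Traces of acid would also ionise the tertiary ether or cyclise 9 to a chroman. The fallback sets out from 3 and brings in the side chain with its geometry already fixed. Iodination ortho to the free 5‑OH (BnMe3N+ ICl2−, CaCO3, CH2Cl2/MeOH, rt) gives (2S)‑5‑hydroxy‑6‑iodo‑7‑methoxy‑2‑(3,4‑dimethoxyphenyl)chroman‑4‑one F3. Stille coupling of it with tributyl[(2E)‑3,7‑dimethylocta‑2,6‑dien‑1‑yl]stannane F4 (made from geranyl chloride and Bu3SnLi), Pd(PPh3)4, DMF, 80 °C, joins C6 to the primary allyl carbon with the E geometry of geraniol. This fallback comes back to the route at 9.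

## Further compounds

F1 | step 2 | (2S)‑5‑{[(2E)‑3,7‑dimethylocta‑2,6‑dien‑1‑yl]oxy}‑7‑methoxy‑2‑(3,4‑dimethoxyphenyl)chroman‑4‑one | COc1ccc([C@@H]2CC(=O)c3c(cc(OC)cc3OC/C=C(\C)CCC=C(C)C)O2)cc1OC
F2 | step 3 | tert‑butyl 3,7‑dimethylocta‑1,6‑dien‑3‑yl carbonate (racemic) | C=CC(C)(CCC=C(C)C)OC(=O)OC(C)(C)C
F3 | step 4 | (2S)‑5‑hydroxy‑6‑iodo‑7‑methoxy‑2‑(3,4‑dimethoxyphenyl)chroman‑4‑one | COc1ccc([C@@H]2CC(=O)c3c(cc(OC)c(I)c3O)O2)cc1OC
F4 | step 4 | tributyl[(2E)‑3,7‑dimethylocta‑2,6‑dien‑1‑yl]stannane | CCCC[Sn](CCCC)(CCCC)C/C=C(\C)CCC=C(C)C
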